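## Analysis of the target

The target is an unsymmetrical diaryl ether. Ring A is a 1,2,4-trisubstituted benzene (hydroxyl at C1′, bridging oxygen at C2′, side chain at C4′). Ring B is a 1,2,3,5-tetrasubstituted benzene (bridging oxygen at C1, hydroxyls at C2 and C3, side chain at C5). Each ring carries the same C15 arm: a farnesyl unit bonded through its C3 with allylic transposition, so that the benzylic carbon is an all-carbon quaternary centre bearing methyl, vinyl and the (3E)-4,8-dimethylnona-3,7-dienyl chain.

These two quaternary carbons are the only stereocentres. They lie eight bonds apart across the ether bridge and cannot influence one another. Their substituents correspond pairwise, yet the descriptors are opposite (R on ring A, S on ring B), so each must be set by reagent control, with opposite sense.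

The six alkenes (two vinyl groups, four trisubstituted, one of them E-configured in each arm) rule out hydrogenolysis, strong protic acid (cation–olefin cyclisation, hydration) and electrophilic oxidants. The catechol of ring B and the phenol of ring A oxidise easily in air and are best unmasked last.

Two things make the synthesis hard: the congested benzylic quaternary centres, and the C2′–O–C1 bond between two electron-rich rings that each carry an oxygen ortho to the bridge, with no activating group for a substitution.

The strategy rests on ring B itself. C1 and C2 can be the two carbons of an alkyne sitting on the oxygen of ring A. C3 (hydroxyl), C6, C5 (arm) and C4 can be the four carbons of a vinylketene O=C3=C6H–C5(arm)=C4H2.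

## Retrosynthetic reasoning

**33 ⇒ 32.** Only the two acetal C–O bonds at O–C1′ and O–C3 are cut. The free catechol and phenol are the most oxidation-prone form of the molecule, so they appear in the last operation. The forward step must cleave two methoxymethyl ethers without protonating the trisubstituted alkenes.

**32 ⇒ 29 ⇒ 28.** The C2–O bond of ring B is cut. C2 lies between the two oxygen-bearing carbons C1 and C3 and is therefore the most acidic ring position once the C3 hydroxyl of 28 is masked (29). A directed lithiation, borylation and oxidation puts the last oxygen in. Introducing this oxygen late leaves a simple terminal alkyne for the ring-forming step. The forward reaction has to metalate C2 of ring B in preference to the position ortho to the acetal on ring A.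

**28 ⇒ 15 + 23 (key disconnection).** Four C–C bonds of ring B are cut: C2–C3 and C1–C6 (alkyne to ketene), C3–C4 (ring closure) and C5–C6 (migration that creates vinylketene 24). This removes the diaryl ether problem altogether, because the bridging oxygen is already bonded to the two alkyne carbons of 15 and no bond is made between two arenes. Both arms are carried in unchanged, and the 1,3-relationship of aryloxy and hydroxyl on ring B follows from the polarity of the reacting partners. The forward reaction has to turn 23 into 24, add it to 15 with the correct orientation (25), open the four-membered ring (26) and close the six-membered one (27, then 28).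

**15 ⇒ 12 ⇒ 10 + 11.** The O–C(sp) bond is cut. Both alkyne carbons come from 11, attached to the phenol oxygen of 10 as the dichlorovinyl ether 12 and then stripped of both chlorines. A phenol is the only functional group ring A has to provide.

**10 ⇒ 7.** The C2′–O bond of ring A is cut. In 7 the two positions ortho to the acetal are equivalent, so a directed metalation can only give one product. This allows ring A to start from a simple para-substituted arene.

**7 ⇒ 4 + 2 (2 ⇒ 1, 4 ⇒ 3).** The bond between C4′ and the quaternary carbon is cut. An aryl nucleophile derived from 4 attacks C3 of phosphate 2 with allylic transposition, creating the quaternary centre and the vinyl group in one step under catalyst control (R). The whole C15 chain with its E-alkene comes intact from 1.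

**23 ⇒ 21 ⇒ 20 ⇒ 19 ⇒ 18.** No skeletal bond of the arm is cut except the one to the methyl carbon added at the aldehyde stage. The diazo group goes on the methyl ketone 21 by deacylative diazo transfer (via 22). That methyl carbon, the future C6 of ring B, comes from addition to aldehyde 19, which is the unmasked form of acetal 18. The ketone is made late because a free enone would not survive the organometallic chemistry that sets the stereocentre.

**18 ⇒ 17 + 2 (17 ⇒ 16).** The bond between the future C5 of ring B and the quaternary carbon is cut. A 1,1-disubstituted alkenyl nucleophile 17 attacks C3 of 2 in the same kind of allylic substitution as for ring A, with the enantiomeric ligand, since the S centre needs attack on the opposite alkene face. 17 already holds C4, C5 and C3 of ring B (methylidene, boron-bearing carbon and acetal carbon) and comes from alkyne 16 in one step.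

## Alternatives that were turned down

**Alternative 1: double lithiation–borylation on a preformed diaryl ether.**
- Disconnection: the two bonds from the quaternary carbons to the first CH2 of each chain.
- Forward key step: the pseudo-meso bis(carbamate) A2 (R carbinol carbon on ring A, S on ring B) would be deprotonated at both benzylic carbons with a hindered alkyllithium base and trapped with two equivalents of the homogeranyl boronate A3. Two 1,2-metallate shifts would give the bis(tertiary boronate) A1, and the boron groups would later be exchanged for vinyl by Zweifel olefination.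
- For: the step is stereospecific, the configuration comes from easily made secondary benzylic alcohols, and both quaternary centres arise in one operation.
- Against: the hindered diaryl ether between two ortho-oxygenated rings still has to be made by C–O coupling. The two carbinol centres need opposite sense on two very similar acetyl groups and so cannot be set in one reduction. A3 needs a separate homologation sequence and is used twice. The ring B carbanion sits para to an oxygen, which slows deprotonation and makes boronate formation more reversible. Two hindered tertiary boronates must then be vinylated and three silyl ethers removed.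
- Comparison: on stereochemical fidelity at the quaternary carbons this route is at least as strong as the chosen one. The chosen strategy offers in its place a synthesis with no aryl C–O coupling, the farnesyl skeleton taken whole from 1, and R and S made by the same catalytic reaction through choice of ligand enantiomer. Step counts are similar.

**Alternative 2: twofold decarboxylative alkenylation to attach the terpene tails.**
- Disconnection: the CH2–CH= bond (C5–C6) of each arm.
- Forward key step: the bis(redox-active ester) A5 would be coupled at a cathode under nickel catalysis with two equivalents of the E-alkenyl iodide A6, giving the tris(methoxymethyl) ether A4 of the target.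
- For: the E geometry is brought in with A6 and retained, the conditions are mild, and A4 is one deprotection from the target, which is fewer steps after the key step than in the chosen route.
- Against: the step addresses none of the real difficulties. Both quaternary stereocentres, the diaryl ether and the oxygenation of ring B are all deferred to A5. Its stereocentres could no longer come from 1 and would need an unrelated asymmetric method on shortened chains. Two radical couplings on one molecule multiply the losses from reduction and mono-coupling.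
- Comparison: it is stronger on late-stage modularity of the tails. The chosen strategy offers the complete arms from a C15 feedstock and makes bonds only where the structure is difficult.

**Alternative 3: ring A by Robinson annulation on the oxygen of ring B.**
- Disconnection: C4′–C5′ and C2′–C3′ of ring A.
- Forward key step: the enamine of aldehyde A8 would add to the aryloxymethyl vinyl ketone A9, and aldol condensation of the keto-aldehyde would give cyclohexenone A7, to be dehydrogenated to the phenol.
- For: like the chosen route it builds one ring on the oxygen of the other, so the C–O bond is a simple phenoxide alkylation. It needs no photochemistry and only cheap reagents.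
- Against: the nucleophilic carbon of A8 is neopentylic, so the conjugate addition to a polymerisable enone is slow. A7 is at the wrong oxidation level, and its dehydrogenation needs an oxidant or a hot metal catalyst in the presence of six alkenes and a trioxygenated arene. Ring B must first be made as a fully substituted pyrogallol derivative carrying its own quaternary centre.
- Comparison: it is equal in avoiding aryl–oxygen coupling and arguably simpler to run. The chosen strategy offers the arene directly at the phenol oxidation level (tautomerisation, no oxidant), regiochemistry fixed by alkyne polarity, and no pre-made ring B.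

Key step: step 13

## Remarks before the steps

- Ligand: (S,S)-L is the imidazolinium sulfonate 2-[(4S,5S)-3-(2,6-diethylphenyl)-4,5-diphenyl-4,5-dihydro-1H-imidazol-3-ium-1-yl]benzenesulfonate; (R,R)-L is its enantiomer.
- Assumption: aryl and alkenyl transfer follow the same sense of induction, and (S,S)-L is taken to give the R product 7; if the first intermediate shows the opposite sense, the two ligand enantiomers are exchanged between steps 3 and 8.

## Route

Step 1
Reactants: 1 (2E,6E)-farnesol
Product: 2 diethyl (2E,6E)-3,7,11-trimethyldodeca-2,6,10-trien-1-yl phosphate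
Conditions: ClP(O)(OEt)2, Et3N, DMAP (cat.), CH2Cl2, 0 °C to rt
Reagents that add atoms: diethyl chlorophosphate, CCOP(=O)(Cl)OCC
Why: O-phosphorylation of a primary allylic alcohol; the alkenes are untouched and the E-phosphate is the electrophile for both allylic substitutions.

Step 2
Reactants: 3 4-bromophenol
Product: 4 1-bromo-4-(methoxymethoxy)benzene
Conditions: MOMCl, i-Pr2NEt, CH2Cl2, 0 °C to rt
Reagents that add atoms: chloromethyl methyl ether, COCCl
Why: Phenol alkylation to the methoxymethyl ether, which survives organolithium and organoaluminium reagents and later directs ortho-metalation.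

Step 3
Reactants: 4 1-bromo-4-(methoxymethoxy)benzene; 2 diethyl (2E,6E)-3,7,11-trimethyldodeca-2,6,10-trien-1-yl phosphate
Product: 7 1-(methoxymethoxy)-4-[(3R,6E)-3,7,11-trimethyldodeca-1,6,10-trien-3-yl]benzene, via aryllithium 5 (not isolated), via arylalane 6 (not isolated)
Conditions: n-BuLi, THF, −78 °C; Et2AlCl, −78 °C to rt; then 2, preformed silver carbene from (S,S)-L and Ag2O (2.5 mol%), CuCl2·2H2O (5 mol%), THF, −30 °C
Reagents that add atoms: none
Why: Copper-catalysed enantioselective allylic substitution (SN2′) with an aryl(dialkyl)aluminium reagent; the divalent copper salt is reduced in situ to the monovalent copper carbene, which transfers aryl to C3 of the E-phosphate anti to the leaving group. The sulfonate-bearing chiral carbene selects the alkene face and so sets the R quaternary centre together with the vinyl group.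

Step 4
Reactants: 7 1-(methoxymethoxy)-4-[(3R,6E)-3,7,11-trimethyldodeca-1,6,10-trien-3-yl]benzene
Product: 10 2-(methoxymethoxy)-5-[(3R,6E)-3,7,11-trimethyldodeca-1,6,10-trien-3-yl]phenol, via lithiated arene 8 (not isolated), via dimethyl boronate 9 (not isolated)
Conditions: s-BuLi, TMEDA, THF, −78 °C; B(OMe)3, −78 °C to rt; then H2O2, aq. NaOH, 0 °C to rt
Reagents that add atoms: hydrogen peroxide, OO
Why: Directed ortho-metalation by the acetal oxygen (the two ortho positions are equivalent), borylation and oxidative 1,2-shift from boron to oxygen; alkaline peroxide does not epoxidise isolated alkenes and the quaternary centre has no acidic hydrogen.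

Step 5
Reactants: 10 2-(methoxymethoxy)-5-[(3R,6E)-3,7,11-trimethyldodeca-1,6,10-trien-3-yl]phenol; 11 trichloroethylene
Product: 12 2-{[(E)-1,2-dichloroethenyl]oxy}-1-(methoxymethoxy)-4-[(3R,6E)-3,7,11-trimethyldodeca-1,6,10-trien-3-yl]benzene
Conditions: KH, THF, 0 °C; then 11, 0 °C to rt
Reagents that add atoms: none
Why: Base-induced elimination from 11 gives dichloroacetylene, to which the potassium phenoxide adds anti, so the E-dichlorovinyl ether forms; this is the standard entry to aryl alkynyl ethers.

Step 6
Reactants: 12 2-{[(E)-1,2-dichloroethenyl]oxy}-1-(methoxymethoxy)-4-[(3R,6E)-3,7,11-trimethyldodeca-1,6,10-trien-3-yl]benzene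
Product: 15 2-(ethynyloxy)-1-(methoxymethoxy)-4-[(3R,6E)-3,7,11-trimethyldodeca-1,6,10-trien-3-yl]benzene, via chloroethynyl ether 13 (not isolated), via lithium acetylide 14 (not isolated)
Conditions: n-BuLi (2.3 equiv), Et2O, −78 to −40 °C; then MeOH, −78 °C
Reagents that add atoms: none
Why: Dehydrochlorination to the chloroalkynyl ether followed by chlorine–lithium exchange gives the lithium acetylide, which is protonated cold. An aryl alkynyl ether cannot undergo the retro-ene loss of ketene that limits alkyl ynol ethers, so it should tolerate the later heating.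

Step 7
Reactants: 16 3,3-diethoxyprop-1-yne
Product: 17 2-(3,3-diethoxyprop-1-en-2-yl)-4,4,5,5-tetramethyl-1,3,2-dioxaborolane
Conditions: B2(pin)2, MeOH, chloro[1,3-bis(2,4,6-trimethylphenyl)imidazolidin-2-ylidene]copper (5 mol%), NaOt-Bu (5 mol%), THF, −50 to −15 °C
Reagents that add atoms: bis(pinacolato)diboron, CC1(C)OB(OC1(C)C)B1OC(C)(C)C(C)(C)O1
Why: Copper-catalysed protoboration of a terminal alkyne; with an N-aryl carbene ligand and a propargylic oxygen substituent the copper–boron addition places boron on the internal carbon, and methanol protonates the alkenylcopper.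

Step 8
Reactants: 17 2-(3,3-diethoxyprop-1-en-2-yl)-4,4,5,5-tetramethyl-1,3,2-dioxaborolane; 2 diethyl (2E,6E)-3,7,11-trimethyldodeca-2,6,10-trien-1-yl phosphate
Product: 18 (3S,6E)-3-(3,3-diethoxyprop-1-en-2-yl)-3,7,11-trimethyldodeca-1,6,10-triene
Conditions: (R,R)-L (cat.), CuCl (cat.), NaOMe, THF, 60 °C
Reagents that add atoms: none
Why: Copper-catalysed enantioselective allylic substitution (SN2′) with an alkenylboronic ester; the copper methoxide exchanges with boron to give the alkenylcopper carbene complex, which attacks C3 of the phosphate. The enantiomeric ligand selects the alkene face opposite to that of step 3 and sets the S centre; the acetal masks the carbonyl during this step.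

Step 9
Reactants: 18 (3S,6E)-3-(3,3-diethoxyprop-1-en-2-yl)-3,7,11-trimethyldodeca-1,6,10-triene
Product: 19 (3S,6E)-3-ethenyl-3,7,11-trimethyl-2-methylidenedodeca-6,10-dienal
Conditions: pyridinium p-toluenesulfonate, acetone/H2O, rt
Reagents that add atoms: water, O
Why: Hydrolysis of an allylic acetal, which ionises easily under a weak acid that leaves the trisubstituted alkenes alone; the quaternary centre cannot epimerise.

Step 10
Reactants: 19 (3S,6E)-3-ethenyl-3,7,11-trimethyl-2-methylidenedodeca-6,10-dienal
Product: 20 (4S,7E)-4-ethenyl-4,8,12-trimethyl-3-methylidenetrideca-7,11-dien-2-ol (both C2 epimers)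
Conditions: MeMgBr, THF, −78 °C; aq. NH4Cl work-up
Reagents that add atoms: methylmagnesium bromide, C[Mg]Br
Why: 1,2-addition of a Grignard reagent to an α-substituted enal; the carbinol configuration is irrelevant because it is oxidised in the next step.

Step 11
Reactants: 20 (4S,7E)-4-ethenyl-4,8,12-trimethyl-3-methylidenetrideca-7,11-dien-2-ol (both C2 epimers)
Product: 21 (4S,7E)-4-ethenyl-4,8,12-trimethyl-3-methylidenetrideca-7,11-dien-2-one
Conditions: Dess–Martin periodinane, pyridine, CH2Cl2, 0 °C to rt
Reagents that add atoms: none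
Why: Dess–Martin oxidation of a secondary allylic alcohol under buffered, non-acidic conditions that do not touch the alkenes; the bulky α-substituent protects the enone from polymerisation.

Step 12
Reactants: 21 (4S,7E)-4-ethenyl-4,8,12-trimethyl-3-methylidenetrideca-7,11-dien-2-one
Product: 23 (4S,7E)-1-diazo-4-ethenyl-4,8,12-trimethyl-3-methylidenetrideca-7,11-dien-2-one, via trifluoroacetyl ketone 22 (not isolated)
Conditions: LiN(SiMe3)2, THF, −78 °C; CF3CO2CH2CF3, −78 °C; aq. HCl work-up; then MsN3, Et3N, H2O (1 equiv), MeCN, rt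
Reagents that add atoms: methanesulfonyl azide, CS(=O)(=O)N=[N+]=[N-]
Why: Detrifluoroacetylative diazo transfer; the methyl group is the only enolisable position, its trifluoroacetyl derivative accepts the diazo group from the sulfonyl azide, and the activating group leaves as the sulfonyl trifluoroacetamide. This avoids acylating diazomethane with an enoyl chloride, where dipolar addition to the conjugated alkene competes.

Step 13
Reactants: 15 2-(ethynyloxy)-1-(methoxymethoxy)-4-[(3R,6E)-3,7,11-trimethyldodeca-1,6,10-trien-3-yl]benzene; 23 (4S,7E)-1-diazo-4-ethenyl-4,8,12-trimethyl-3-methylidenetrideca-7,11-dien-2-one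
Product: 28 3-{2-(methoxymethoxy)-5-[(3R,6E)-3,7,11-trimethyldodeca-1,6,10-trien-3-yl]phenoxy}-5-[(3S,6E)-3,7,11-trimethyldodeca-1,6,10-trien-3-yl]phenol, via vinylketene 24 (not isolated), via vinylcyclobutenone 25 (not isolated), via dienylketene 26 (not isolated), via cyclohexadienone 27 (not isolated)
Conditions: 15 (1.2 equiv), hν (λ > 300 nm, Pyrex), degassed ClCH2CH2Cl, rt; then 80 °C
Reagents that add atoms: none
Why: Irradiation above 300 nm, where the diazoketone absorbs and the arene and alkenes do not, expels nitrogen from 23, and the alkenyl group migrates to the carbene carbon (Wolff rearrangement) to give vinylketene 24. The ketene adds to the electron-rich triple bond of 15 in a [2+2] cycloaddition in which the terminal CH carbon bonds to the ketene carbonyl carbon and the oxygen-bearing carbon to the ketene α-carbon, giving 25. 4π-Electrocyclic opening of 25, thermal or photochemical, gives dienylketene 26 with the ketene and the methylidene terminus on the same side. Ring B is then closed by thermal disrotatory 6π-electrocyclisation, which forms the C3–C4 bond of the six-membered carbocycle (27), and tautomerisation gives phenol 28; heating at 80 °C completes these last stages. The closest known reaction type is the Danheiser benzannulation in its photochemical Wolff variant with alkoxy- and siloxyalkynes, used here with an aryloxyalkyne. No stereocentre is formed: the sp3 ring carbon of 25 is lost on ring opening, and both quaternary centres are spectators that cannot epimerise. The step needs regioselectivity in the [2+2] event, secured by the oxygen-polarised alkyne so that the aryloxy group ends meta to the new hydroxyl, and chemoselectivity for the alkyne over the six chain alkenes, secured by the much higher reactivity of an ynol ether toward ketenes and by a small excess of 15 at high concentration.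

Step 14
Reactants: 28 3-{2-(methoxymethoxy)-5-[(3R,6E)-3,7,11-trimethyldodeca-1,6,10-trien-3-yl]phenoxy}-5-[(3S,6E)-3,7,11-trimethyldodeca-1,6,10-trien-3-yl]phenol
Product: 29 1-(methoxymethoxy)-2-{3-(methoxymethoxy)-5-[(3S,6E)-3,7,11-trimethyldodeca-1,6,10-trien-3-yl]phenoxy}-4-[(3R,6E)-3,7,11-trimethyldodeca-1,6,10-trien-3-yl]benzene
Conditions: MOMCl, i-Pr2NEt, CH2Cl2, 0 °C to rt
Reagents that add atoms: chloromethyl methyl ether, COCCl
Why: Phenol alkylation; the new acetal is the second directing group for the metalation at C2 of ring B and is removed together with the one on ring A.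

Step 15
Reactants: 29 1-(methoxymethoxy)-2-{3-(methoxymethoxy)-5-[(3S,6E)-3,7,11-trimethyldodeca-1,6,10-trien-3-yl]phenoxy}-4-[(3R,6E)-3,7,11-trimethyldodeca-1,6,10-trien-3-yl]benzene
Product: 32 2-(methoxymethoxy)-6-{2-(methoxymethoxy)-5-[(3R,6E)-3,7,11-trimethyldodeca-1,6,10-trien-3-yl]phenoxy}-4-[(3S,6E)-3,7,11-trimethyldodeca-1,6,10-trien-3-yl]phenol, via ring B aryllithium 30 (not isolated), via ring B dimethyl boronate 31 (not isolated)
Conditions: n-BuLi (1.1 equiv), THF, −20 to 0 °C; B(OMe)3, −78 °C to rt; then H2O2, aq. NaOH, 0 °C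
Reagents that add atoms: hydrogen peroxide, OO
Why: Directed ortho-metalation at the ring B carbon flanked by two oxygen substituents, which is the most acidic position (cooperative 1,3-directing effect), then borylation and oxidation. The competing site on ring A has only one directing group, and the positions next to the quaternary carbons are shielded.

Step 16
Reactants: 32 2-(methoxymethoxy)-6-{2-(methoxymethoxy)-5-[(3R,6E)-3,7,11-trimethyldodeca-1,6,10-trien-3-yl]phenoxy}-4-[(3S,6E)-3,7,11-trimethyldodeca-1,6,10-trien-3-yl]phenol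
Product: 33 3-{2-hydroxy-5-[(3R,6E)-3,7,11-trimethyldodeca-1,6,10-trien-3-yl]phenoxy}-5-[(3S,6E)-3,7,11-trimethyldodeca-1,6,10-trien-3-yl]benzene-1,2-diol
Conditions: ZnBr2, n-PrSH, CH2Cl2, 0 °C to rt; work-up under argon
Reagents that add atoms: none
Why: Lewis acid-assisted transfer of the methoxymethyl groups to the thiol cleaves both aryl acetals quickly without protic acid, so the trisubstituted alkenes should not cyclise or hydrate; the air-sensitive catechol is released only here.

## Compound list

1 | (2E,6E)-3,7,11-trimethyldodeca-2,6,10-trien-1-ol ((2E,6E)-farnesol) | OC/C=C(\C)CC/C=C(\C)CCC=C(C)C | starting material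
2 | diethyl (2E,6E)-3,7,11-trimethyldodeca-2,6,10-trien-1-yl phosphate | CCOP(=O)(OCC)OC/C=C(\C)CC/C=C(\C)CCC=C(C)C | intermediate
3 | 4-bromophenol | Oc1ccc(Br)cc1 | starting material
4 | 1-bromo-4-(methoxymethoxy)benzene | COCOc1ccc(Br)cc1 | intermediate
5 | [4-(methoxymethoxy)phenyl]lithium | [Li]c1ccc(OCOC)cc1 | intermediate
6 | diethyl[4-(methoxymethoxy)phenyl]alumane | CC[Al](CC)c1ccc(OCOC)cc1 | intermediate
7 | 1-(methoxymethoxy)-4-[(3R,6E)-3,7,11-trimethyldodeca-1,6,10-trien-3-yl]benzene | C=C[C@@](C)(CC/C=C(\C)CCC=C(C)C)c1ccc(OCOC)cc1 | intermediate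
8 | {2-(methoxymethoxy)-5-[(3R,6E)-3,7,11-trimethyldodeca-1,6,10-trien-3-yl]phenyl}lithium | C=C[C@@](C)(CC/C=C(\C)CCC=C(C)C)c1ccc(OCOC)c([Li])c1 | intermediate
9 | dimethyl {2-(methoxymethoxy)-5-[(3R,6E)-3,7,11-trimethyldodeca-1,6,10-trien-3-yl]phenyl}boronate | C=C[C@@](C)(CC/C=C(\C)CCC=C(C)C)c1ccc(OCOC)c(B(OC)OC)c1 | intermediate
10 | 2-(methoxymethoxy)-5-[(3R,6E)-3,7,11-trimethyldodeca-1,6,10-trien-3-yl]phenol | C=C[C@@](C)(CC/C=C(\C)CCC=C(C)C)c1ccc(OCOC)c(O)c1 | intermediate
11 | trichloroethylene (1,1,2-trichloroethene) | ClC=C(Cl)Cl | starting material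
12 | 2-{[(E)-1,2-dichloroethenyl]oxy}-1-(methoxymethoxy)-4-[(3R,6E)-3,7,11-trimethyldodeca-1,6,10-trien-3-yl]benzene | C=C[C@@](C)(CC/C=C(\C)CCC=C(C)C)c1ccc(OCOC)c(O/C(Cl)=C\Cl)c1 | intermediate
13 | 2-[(chloroethynyl)oxy]-1-(methoxymethoxy)-4-[(3R,6E)-3,7,11-trimethyldodeca-1,6,10-trien-3-yl]benzene | C=C[C@@](C)(CC/C=C(\C)CCC=C(C)C)c1ccc(OCOC)c(OC#CCl)c1 | intermediate
14 | ({2-(methoxymethoxy)-5-[(3R,6E)-3,7,11-trimethyldodeca-1,6,10-trien-3-yl]phenoxy}ethynyl)lithium | C=C[C@@](C)(CC/C=C(\C)CCC=C(C)C)c1ccc(OCOC)c(OC#C[Li])c1 | intermediate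
15 | 2-(ethynyloxy)-1-(methoxymethoxy)-4-[(3R,6E)-3,7,11-trimethyldodeca-1,6,10-trien-3-yl]benzene | C=C[C@@](C)(CC/C=C(\C)CCC=C(C)C)c1ccc(OCOC)c(OC#C)c1 | intermediate
16 | 3,3-diethoxyprop-1-yne | C#CC(OCC)OCC | starting material
17 | 2-(3,3-diethoxyprop-1-en-2-yl)-4,4,5,5-tetramethyl-1,3,2-dioxaborolane | C=C(B1OC(C)(C)C(C)(C)O1)C(OCC)OCC | intermediate
18 | (3S,6E)-3-(3,3-diethoxyprop-1-en-2-yl)-3,7,11-trimethyldodeca-1,6,10-triene | C=C(C(OCC)OCC)[C@](C)(C=C)CC/C=C(\C)CCC=C(C)C | intermediate
19 | (3S,6E)-3-ethenyl-3,7,11-trimethyl-2-methylidenedodeca-6,10-dienal | C=C(C=O)[C@](C)(C=C)CC/C=C(\C)CCC=C(C)C | intermediate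
20 | (4S,7E)-4-ethenyl-4,8,12-trimethyl-3-methylidenetrideca-7,11-dien-2-ol (both C2 epimers) | C=C(C(C)O)[C@](C)(C=C)CC/C=C(\C)CCC=C(C)C | intermediate
21 | (4S,7E)-4-ethenyl-4,8,12-trimethyl-3-methylidenetrideca-7,11-dien-2-one | C=C(C(C)=O)[C@](C)(C=C)CC/C=C(\C)CCC=C(C)C | intermediate
22 | (6S,9E)-6-ethenyl-1,1,1-trifluoro-6,10,14-trimethyl-5-methylidenepentadeca-9,13-diene-2,4-dione | C=C(C(=O)CC(=O)C(F)(F)F)[C@](C)(C=C)CC/C=C(\C)CCC=C(C)C | intermediate
23 | (4S,7E)-1-diazo-4-ethenyl-4,8,12-trimethyl-3-methylidenetrideca-7,11-dien-2-one | C=C(C(=O)C=[N+]=[N-])[C@](C)(C=C)CC/C=C(\C)CCC=C(C)C | intermediate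
24 | (4S,7E)-4-ethenyl-4,8,12-trimethyl-3-methylidenetrideca-1,7,11-trien-1-one | C=C(C=C=O)[C@](C)(C=C)CC/C=C(\C)CCC=C(C)C | intermediate
25 | 4-[(3S,6E)-3-ethenyl-3,7,11-trimethyldodeca-1,6,10-trien-2-yl]-3-{2-(methoxymethoxy)-5-[(3R,6E)-3,7,11-trimethyldodeca-1,6,10-trien-3-yl]phenoxy}cyclobut-2-en-1-one (both C4 epimers) | C=C[C@@](C)(CC/C=C(\C)CCC=C(C)C)c1ccc(OCOC)c(OC2=CC(=O)C2C(=C)[C@](C)(C=C)CC/C=C(\C)CCC=C(C)C)c1 | intermediate
26 | (3E,6S,9E)-6-ethenyl-3-{2-(methoxymethoxy)-5-[(3R,6E)-3,7,11-trimethyldodeca-1,6,10-trien-3-yl]phenoxy}-6,10,14-trimethyl-5-methylidenepentadeca-1,3,9,13-tetraen-1-one | C=C[C@@](C)(CC/C=C(\C)CCC=C(C)C)c1ccc(OCOC)c(O/C(=C/C(=C)[C@](C)(C=C)CC/C=C(\C)CCC=C(C)C)C=C=O)c1 | intermediate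
27 | 3-{2-(methoxymethoxy)-5-[(3R,6E)-3,7,11-trimethyldodeca-1,6,10-trien-3-yl]phenoxy}-5-[(3S,6E)-3,7,11-trimethyldodeca-1,6,10-trien-3-yl]cyclohexa-2,4-dien-1-one | C=C[C@@](C)(CC/C=C(\C)CCC=C(C)C)c1ccc(OCOC)c(OC2=CC(=O)CC([C@](C)(C=C)CC/C=C(\C)CCC=C(C)C)=C2)c1 | intermediate
28 | 3-{2-(methoxymethoxy)-5-[(3R,6E)-3,7,11-trimethyldodeca-1,6,10-trien-3-yl]phenoxy}-5-[(3S,6E)-3,7,11-trimethyldodeca-1,6,10-trien-3-yl]phenol | C=C[C@@](C)(CC/C=C(\C)CCC=C(C)C)c1ccc(OCOC)c(Oc2cc([C@](C)(C=C)CC/C=C(\C)CCC=C(C)C)cc(O)c2)c1 | intermediate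
29 | 1-(methoxymethoxy)-2-{3-(methoxymethoxy)-5-[(3S,6E)-3,7,11-trimethyldodeca-1,6,10-trien-3-yl]phenoxy}-4-[(3R,6E)-3,7,11-trimethyldodeca-1,6,10-trien-3-yl]benzene | C=C[C@@](C)(CC/C=C(\C)CCC=C(C)C)c1ccc(OCOC)c(Oc2cc([C@](C)(C=C)CC/C=C(\C)CCC=C(C)C)cc(OCOC)c2)c1 | intermediate
30 | {2-(methoxymethoxy)-6-{2-(methoxymethoxy)-5-[(3R,6E)-3,7,11-trimethyldodeca-1,6,10-trien-3-yl]phenoxy}-4-[(3S,6E)-3,7,11-trimethyldodeca-1,6,10-trien-3-yl]phenyl}lithium | C=C[C@@](C)(CC/C=C(\C)CCC=C(C)C)c1ccc(OCOC)c(Oc2cc([C@](C)(C=C)CC/C=C(\C)CCC=C(C)C)cc(OCOC)c2[Li])c1 | intermediate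
31 | dimethyl {2-(methoxymethoxy)-6-{2-(methoxymethoxy)-5-[(3R,6E)-3,7,11-trimethyldodeca-1,6,10-trien-3-yl]phenoxy}-4-[(3S,6E)-3,7,11-trimethyldodeca-1,6,10-trien-3-yl]phenyl}boronate | C=C[C@@](C)(CC/C=C(\C)CCC=C(C)C)c1ccc(OCOC)c(Oc2cc([C@](C)(C=C)CC/C=C(\C)CCC=C(C)C)cc(OCOC)c2B(OC)OC)c1 | intermediate
32 | 2-(methoxymethoxy)-6-{2-(methoxymethoxy)-5-[(3R,6E)-3,7,11-trimethyldodeca-1,6,10-trien-3-yl]phenoxy}-4-[(3S,6E)-3,7,11-trimethyldodeca-1,6,10-trien-3-yl]phenol | C=C[C@@](C)(CC/C=C(\C)CCC=C(C)C)c1ccc(OCOC)c(Oc2cc([C@](C)(C=C)CC/C=C(\C)CCC=C(C)C)cc(OCOC)c2O)c1 | intermediate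
33 | 3-{2-hydroxy-5-[(3R,6E)-3,7,11-trimethyldodeca-1,6,10-trien-3-yl]phenoxy}-5-[(3S,6E)-3,7,11-trimethyldodeca-1,6,10-trien-3-yl]benzene-1,2-diol | C=C[C@@](C)(CC/C=C(\C)CCC=C(C)C)c1ccc(O)c(Oc2cc([C@](C)(C=C)CC/C=C(\C)CCC=C(C)C)cc(O)c2O)c1 | target

## Step count and least certain steps

Total step count: 16.
Longest linear sequence: 10 steps (steps 1, 8, 9, 10, 11, 12, 13, 14, 15, 16, from 1 to 33).

**Step 13 (key step).** The most likely failure is capture of the ketocarbene or of vinylketene 24 before the alkyne is engaged. This could happen by intramolecular cyclopropanation or [2+2] addition to the nearby vinyl group or chain alkenes, or by acylation of the phenol already formed. Slow decay of the aryloxyalkyne under light and heat is a second route to loss. All of these are rate competitions that the bulky quaternary group next to the ketene makes less favourable for the desired bimolecular step.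

Fallback, setting out from 2 and from 9 and returning at 29: ring B is taken from a preformed arene and the ether is made by coupling.
- 3,5-Dibromophenol is methoxymethylated to 1,3-dibromo-5-(methoxymethoxy)benzene F1.
- Monolithiation (n-BuLi, Et2O, −78 °C), transmetalation with Et2AlCl and the allylic arylation of 2 as in step 3, but with (R,R)-L, should give 1-bromo-3-(methoxymethoxy)-5-[(3S,6E)-3,7,11-trimethyldodeca-1,6,10-trien-3-yl]benzene F2.
- Bromine–lithium exchange, B(OMe)3 and H2O2/NaOH should give 3-(methoxymethoxy)-5-[(3S,6E)-3,7,11-trimethyldodeca-1,6,10-trien-3-yl]phenol F3.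
- Boronate 9 of step 4 is hydrolysed instead of oxidised to {2-(methoxymethoxy)-5-[(3R,6E)-3,7,11-trimethyldodeca-1,6,10-trien-3-yl]phenyl}boronic acid F4.
- Chan–Lam coupling of F3 with F4 (Cu(OAc)2, pyridine, 4 Å molecular sieves, CH2Cl2, air) should give 29.

**Step 8.** Transfer of the α-branched alkenyl group from boron to copper and its addition to the trisubstituted alkene may be too slow, because the new bond joins a 1,1-disubstituted alkenyl carbon to a quaternary carbon. Direct SN2 substitution or loss of facial control would then take over.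

Fallback, setting out from 2 and returning at 19: a slim alkynyl nucleophile sets the centre and the methylidene is added afterwards.
- (Trimethylsilyl)acetylene is metalated with (i-Bu)2AlH and catalytic Et3N, and the alkynylalane is added to 2 with the silver carbene of (R,R)-L and CuCl2·2H2O to give (3S,6E)-3,7,11-trimethyl-3-[(trimethylsilyl)ethynyl]dodeca-1,6,10-triene F5.
- K2CO3 in MeOH gives (3S,6E)-3-ethynyl-3,7,11-trimethyldodeca-1,6,10-triene F6.
- Copper-catalysed anti-Markovnikov protoboration (CuCl, Xantphos, NaOt-Bu, B2(pin)2, MeOH), which leaves alkenes alone, gives 2-[(1E,3S,6E)-3-ethenyl-3,7,11-trimethyldodeca-1,6,10-trien-1-yl]-4,4,5,5-tetramethyl-1,3,2-dioxaborolane F7.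
- Oxidation with NaBO3·4H2O gives (3R,6E)-3-ethenyl-3,7,11-trimethyldodeca-6,10-dienal F8.
- α-Methylenation (aqueous formaldehyde, pyrrolidine, propionic acid, i-PrOH, 45 °C) gives 19.

**Step 6.** The terminal aryloxyacetylene may be lost by oligomerisation or hydration during work-up and concentration, and excess n-BuLi may begin to metalate the ring next to the acetal.

Fallback, setting out from 12 and returning at 28: the alkyne is carried in capped form.
- The lithium acetylide 14 is quenched with Me3SiCl instead of methanol, giving 1-(methoxymethoxy)-4-[(3R,6E)-3,7,11-trimethyldodeca-1,6,10-trien-3-yl]-2-{[(trimethylsilyl)ethynyl]oxy}benzene F9, which can be purified and stored.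
- Benzannulation of F9 with 23 under the conditions of step 13 should place silicon on the ring carbon between the two oxygens, giving 3-{2-(methoxymethoxy)-5-[(3R,6E)-3,7,11-trimethyldodeca-1,6,10-trien-3-yl]phenoxy}-5-[(3S,6E)-3,7,11-trimethyldodeca-1,6,10-trien-3-yl]-2-(trimethylsilyl)phenol F10.
- Protodesilylation (Bu4NF, wet THF) gives 28.

**Step 15.** Metalation may also occur on ring A ortho to its acetal, giving regioisomeric phenols after oxidation, since that site is less hindered even though it has only one directing group.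

Fallback, setting out from 28 (step 14 omitted) and returning at 33: the free phenol directs an electrophile instead.
- Magnesium-mediated ortho-formylation (MgCl2, Et3N, paraformaldehyde, MeCN, reflux) should go to the ortho position next to the aryloxy group, because the other ortho position adjoins the quaternary carbon, giving 2-hydroxy-6-{2-(methoxymethoxy)-5-[(3R,6E)-3,7,11-trimethyldodeca-1,6,10-trien-3-yl]phenoxy}-4-[(3S,6E)-3,7,11-trimethyldodeca-1,6,10-trien-3-yl]benzaldehyde F11.
- Dakin oxidation (H2O2, aq. NaOH, THF) gives 3-{2-(methoxymethoxy)-5-[(3R,6E)-3,7,11-trimethyldodeca-1,6,10-trien-3-yl]phenoxy}-5-[(3S,6E)-3,7,11-trimethyldodeca-1,6,10-trien-3-yl]benzene-1,2-diol F12.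
- Removal of the one remaining acetal (ZnBr2, n-PrSH, CH2Cl2) gives 33.

## Further compounds

F1 | step 13 | 1,3-dibromo-5-(methoxymethoxy)benzene | COCOc1cc(Br)cc(Br)c1
F2 | step 13 | 1-bromo-3-(methoxymethoxy)-5-[(3S,6E)-3,7,11-trimethyldodeca-1,6,10-trien-3-yl]benzene | COCOc1cc(Br)cc([C@](C)(C=C)CC/C=C(\C)CCC=C(C)C)c1
F3 | step 13 | 3-(methoxymethoxy)-5-[(3S,6E)-3,7,11-trimethyldodeca-1,6,10-trien-3-yl]phenol | COCOc1cc(O)cc([C@](C)(C=C)CC/C=C(\C)CCC=C(C)C)c1
F4 | step 13 | {2-(methoxymethoxy)-5-[(3R,6E)-3,7,11-trimethyldodeca-1,6,10-trien-3-yl]phenyl}boronic acid | C=C[C@@](C)(CC/C=C(\C)CCC=C(C)C)c1ccc(OCOC)c(B(O)O)c1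
F5 | step 8 | (3S,6E)-3,7,11-trimethyl-3-[(trimethylsilyl)ethynyl]dodeca-1,6,10-triene | C[Si](C)(C)C#C[C@](C)(C=C)CC/C=C(\C)CCC=C(C)C
F6 | step 8 | (3S,6E)-3-ethynyl-3,7,11-trimethyldodeca-1,6,10-triene | C#C[C@](C)(C=C)CC/C=C(\C)CCC=C(C)C
F7 | step 8 | 2-[(1E,3S,6E)-3-ethenyl-3,7,11-trimethyldodeca-1,6,10-trien-1-yl]-4,4,5,5-tetramethyl-1,3,2-dioxaborolane | CC1(C)OB(/C=C/[C@](C)(C=C)CC/C=C(\C)CCC=C(C)C)OC1(C)C
F8 | step 8 | (3R,6E)-3-ethenyl-3,7,11-trimethyldodeca-6,10-dienal | O=CC[C@](C)(C=C)CC/C=C(\C)CCC=C(C)C
F9 | step 6 | 1-(methoxymethoxy)-4-[(3R,6E)-3,7,11-trimethyldodeca-1,6,10-trien-3-yl]-2-{[(trimethylsilyl)ethynyl]oxy}benzene | C=C[C@@](C)(CC/C=C(\C)CCC=C(C)C)c1ccc(OCOC)c(OC#C[Si](C)(C)C)c1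
F10 | step 6 | 3-{2-(methoxymethoxy)-5-[(3R,6E)-3,7,11-trimethyldodeca-1,6,10-trien-3-yl]phenoxy}-5-[(3S,6E)-3,7,11-trimethyldodeca-1,6,10-trien-3-yl]-2-(trimethylsilyl)phenol | C=C[C@@](C)(CC/C=C(\C)CCC=C(C)C)c1ccc(OCOC)c(Oc2cc([C@](C)(C=C)CC/C=C(\C)CCC=C(C)C)cc(O)c2[Si](C)(C)C)c1
F11 | step 15 | 2-hydroxy-6-{2-(methoxymethoxy)-5-[(3R,6E)-3,7,11-trimethyldodeca-1,6,10-trien-3-yl]phenoxy}-4-[(3S,6E)-3,7,11-trimethyldodeca-1,6,10-trien-3-yl]benzaldehyde | C=C[C@@](C)(CC/C=C(\C)CCC=C(C)C)c1ccc(OCOC)c(Oc2cc([C@](C)(C=C)CC/C=C(\C)CCC=C(C)C)cc(O)c2C=O)c1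
F12 | step 15 | 3-{2-(methoxymethoxy)-5-[(3R,6E)-3,7,11-trimethyldodeca-1,6,10-trien-3-yl]phenoxy}-5-[(3S,6E)-3,7,11-trimethyldodeca-1,6,10-trien-3-yl]benzene-1,2-diol | C=C[C@@](C)(CC/C=C(\C)CCC=C(C)C)c1ccc(OCOC)c(Oc2cc([C@](C)(C=C)CC/C=C(\C)CCC=C(C)C)cc(O)c2O)c1
A1 | alternative 1 | diaryl ether bis(tertiary pinacol boronate) in which each benzylic carbon bears methyl, boron and the (3E)-4,8-dimethylnona-3,7-dienyl chain, as its tris(triisopropylsilyl) ether | CC1(C)OB(OC1(C)C)[C@@](C)(CC/C=C(\C)CCC=C(C)C)c1ccc(O[Si](C(C)C)(C(C)C)C(C)C)c(Oc2cc([C@](C)(B3OC(C)(C)C(C)(C)O3)CC/C=C(\C)CCC=C(C)C)cc(O[Si](C(C)C)(C(C)C)C(C)C)c2O[Si](C(C)C)(C(C)C)C(C)C)c1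
A2 | alternative 1 | diaryl ether bis(N,N-diisopropylcarbamate) of the two 1-arylethanols, R at the ring A carbinol carbon and S at the ring B carbinol carbon, as its tris(triisopropylsilyl) ether | C[C@@H](OC(=O)N(C(C)C)C(C)C)c1ccc(O[Si](C(C)C)(C(C)C)C(C)C)c(Oc2cc([C@H](C)OC(=O)N(C(C)C)C(C)C)cc(O[Si](C(C)C)(C(C)C)C(C)C)c2O[Si](C(C)C)(C(C)C)C(C)C)c1
A3 | alternative 1 | 2-[(3E)-4,8-dimethylnona-3,7-dien-1-yl]-4,4,5,5-tetramethyl-1,3,2-dioxaborolane | CC(C)=CCC/C(C)=C/CCB1OC(C)(C)C(C)(C)O1
A4 | alternative 2 | tris(methoxymethyl) ether of the target | C=C[C@@](C)(CC/C=C(\C)CCC=C(C)C)c1ccc(OCOC)c(Oc2cc([C@](C)(C=C)CC/C=C(\C)CCC=C(C)C)cc(OCOC)c2OCOC)c1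
A5 | alternative 2 | bis(1,3-dioxoisoindolin-2-yl) ester of the diaryl ether diacid in which each quaternary carbon bears methyl, vinyl and a 2-carboxyethyl group, as its tris(methoxymethyl) ether | C=C[C@@](C)(CCC(=O)ON1C(=O)c2ccccc2C1=O)c1ccc(OCOC)c(Oc2cc([C@](C)(C=C)CCC(=O)ON3C(=O)c4ccccc4C3=O)cc(OCOC)c2OCOC)c1
A6 | alternative 2 | (1E)-1-iodo-2,6-dimethylhepta-1,5-diene | I/C=C(\C)CCC=C(C)C
A7 | alternative 3 | 2-{2,3-bis(methoxymethoxy)-5-[(3S,6E)-3,7,11-trimethyldodeca-1,6,10-trien-3-yl]phenoxy}-4-[(3R,6E)-3,7,11-trimethyldodeca-1,6,10-trien-3-yl]cyclohex-2-en-1-one (ring CH centre unassigned) | O=C1CCC([C@@](C)(C=C)CC/C=C(\C)CCC=C(C)C)C=C1Oc1cc([C@](C)(C=C)CC/C=C(\C)CCC=C(C)C)cc(OCOC)c1OCOC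
A8 | alternative 3 | (3S,6E)-3-ethenyl-3,7,11-trimethyldodeca-6,10-dienal | O=CC[C@@](C)(C=C)CC/C=C(\C)CCC=C(C)C
A9 | alternative 3 | 1-{2,3-bis(methoxymethoxy)-5-[(3S,6E)-3,7,11-trimethyldodeca-1,6,10-trien-3-yl]phenoxy}but-3-en-2-one | C=CC(=O)COc1cc([C@](C)(C=C)CC/C=C(\C)CCC=C(C)C)cc(OCOC)c1OCOC
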